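**Retrosynthetic overview**
1. Target 6 ⇒ triol 5, by disconnecting the O–CH3 bond at the 4-oxygen. This is the last and key step: site-selective O-methylation of the one non-chelated, most acidic OH.
2. Triol 5 ⇒ 2,4,6-trihydroxybenzophenone 3 + two prenyl bromide 4 (double C-prenylation at the two free ring carbons).
3. Ketone 3 ⇒ phloroglucinol 1 + benzoyl chloride 2 (Friedel–Crafts C-acylation).
4. No ring is formed: both benzene rings come from the starting materials, and the route is linear.

Assumption: the target has no stereocentre and no stereogenic double bond, so it is achiral and the route makes the constitution given.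

**Step 1**
Reactants: 1 phloroglucinol (benzene-1,3,5-triol, anhydrous); 2 benzoyl chloride (1.0 equiv)
Product: 3 2,4,6-trihydroxybenzophenone, (2,4,6-trihydroxyphenyl)(phenyl)methanone
Conditions: AlCl3 (3.5 equiv), PhNO2, 70 °C, 3 h; then ice/aq. HCl
Reagents that add atoms: none
Why: Friedel–Crafts acylation of the very electron-rich triol; the first benzoyl group deactivates the ring and chelates, so acylation stops at the mono-ketone, and any O-benzoate formed returns to the C-acyl product by Fries rearrangement under AlCl3.

**Step 2**
Reactants: 3 2,4,6-trihydroxybenzophenone; 4 prenyl bromide (1-bromo-3-methylbut-2-ene, 2.1 equiv)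
Product: 5 (2,4,6-trihydroxy-3,5-bis(3-methylbut-2-en-1-yl)phenyl)(phenyl)methanone
Conditions: 10% aq. KOH (3.0 equiv), 0 °C, 2 h; then 1 M HCl to pH 3
Reagents that add atoms: none
Why: C-alkylation of an ambident phenolate; in water the phenolate oxygens are hydrogen-bonded, so the soft allylic bromide attacks the two free ring carbons C3 and C5, and low temperature with about two equivalents limits geminal over-prenylation.

**Step 3**
Reactants: 5 (2,4,6-trihydroxy-3,5-bis(3-methylbut-2-en-1-yl)phenyl)(phenyl)methanone
Product: 6 (2,6-dihydroxy-4-methoxy-3,5-bis(3-methylbut-2-en-1-yl)phenyl)(phenyl)methanone (target)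
Conditions: O-methyl-N,N'-diisopropylisourea (1.15 equiv), dry THF, 45 °C, 16 h, no added acid or base
Reagents that add atoms: O-methyl-N,N'-diisopropylisourea, COC(=NC(C)C)NC(C)C
Why: Proposed new method: acidity-gated O-methyl transfer from a neutral O-alkylisourea, used here to pick one of three phenolic OH groups in a C-alkylation-prone polyprenylated acylphloroglucinol, a substrate type on which it has not been shown; the isourea (conjugate acid pKa estimated near 10) is protonated only by the 4-OH, a vinylogous carboxylic acid para to the benzoyl carbonyl (pKa estimated near 8) that is not held in the O–H···O=C chelate, and the resulting isouronium/4-phenoxide contact ion pair collapses by SN2 attack of the phenoxide oxygen on the O-methyl carbon with loss of neutral N,N'-diisopropylurea, while the less acidic, chelated 2- and 6-OH groups are not ionised, no metal cation or free base is present to steer methylation to C3/C5, and no acid is present to cyclise the ortho-prenylphenols to chromans; the closest known reaction type is O-alkylisourea esterification of carboxylic acids (proton transfer, then SN2 at the O-alkyl carbon), the same gating logic as diazomethane methylation.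

**Compound list**
1 | phloroglucinol (benzene-1,3,5-triol) | Oc1cc(O)cc(O)c1 | starting material
2 | benzoyl chloride | O=C(Cl)c1ccccc1 | starting material
3 | 2,4,6-trihydroxybenzophenone, (2,4,6-trihydroxyphenyl)(phenyl)methanone | O=C(c1ccccc1)c1c(O)cc(O)cc1O | intermediate
4 | prenyl bromide (1-bromo-3-methylbut-2-ene) | CC(C)=CCBr | starting material
5 | (2,4,6-trihydroxy-3,5-bis(3-methylbut-2-en-1-yl)phenyl)(phenyl)methanone | CC(C)=CCc1c(O)c(CC=C(C)C)c(O)c(C(=O)c2ccccc2)c1O | intermediate
6 | (2,6-dihydroxy-4-methoxy-3,5-bis(3-methylbut-2-en-1-yl)phenyl)(phenyl)methanone | COc1c(CC=C(C)C)c(O)c(C(=O)c2ccccc2)c(O)c1CC=C(C)C | target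

**Total step count:** 3. Compound 3 is also a catalogue compound; buying it leaves 2 steps, but 1 and 2 are far cheaper.
**Longest linear sequence:** 3

**Steps most likely to fail**

Step 3 (the proposed new step). The 4-oxygen sits between two prenyl groups and the ion pair may be poorly populated in THF, so the reaction may be slow; excess reagent could also begin to methylate a chelated OH. The fallback uses known chemistry and reverses the order of events. It sets out from 3: Me2SO4 (1.0 equiv), K2CO3, acetone, room temperature methylates the non-chelated para OH to give cotoin, (2,6-dihydroxy-4-methoxyphenyl)(phenyl)methanone F1. Double C-prenylation of F1 with 4 (aq. KOH, 0 °C, or DBU in THF) then gives the target directly, so it comes back to the route at 6.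

Step 2. Direct C-prenylation gives a statistical mixture of mono-, di-, geminal tri-prenyl and O-prenyl products, and the isolated yield of 5 is expected near 40%. The fallback replaces direct C-alkylation with O-allylation, sigmatropic rearrangement and olefin metathesis. It sets out from 3: allyl bromide (2.2 equiv), K2CO3, acetone, reflux gives (2,4-bis(allyloxy)-6-hydroxyphenyl)(phenyl)methanone F2. Heating in N,N-diethylaniline at 200 °C moves both allyl groups to carbon by Claisen and para-Claisen–Cope rearrangement; every pathway converges on (3,5-diallyl-2,4,6-trihydroxyphenyl)(phenyl)methanone F3. Cross-metathesis with excess 2-methylbut-2-ene and second-generation Grubbs catalyst (H2IMes)(PCy3)Cl2Ru=CHPh (5 mol%) in CH2Cl2 at 40 °C converts both allyl groups to prenyl, and it comes back to the route at 5.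

Step 1. Wet phloroglucinol destroys AlCl3, and O-benzoylation or double acylation can lower the yield. The fallback is the Houben–Hoesch route, which uses a nitrile instead of an acyl chloride. It sets out from 1: benzonitrile, ZnCl2, dry HCl gas, Et2O, 0 °C precipitates the ketiminium salt (2,4,6-trihydroxyphenyl)(phenyl)methaniminium chloride F4. Boiling F4 in water hydrolyses it to the ketone, and it comes back to the route at 3.

**Further compounds**
F1 | step 3 | cotoin, (2,6-dihydroxy-4-methoxyphenyl)(phenyl)methanone | COc1cc(O)c(C(=O)c2ccccc2)c(O)c1
F2 | step 2 | (2,4-bis(allyloxy)-6-hydroxyphenyl)(phenyl)methanone | C=CCOc1cc(O)c(C(=O)c2ccccc2)c(OCC=C)c1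
F3 | step 2 | (3,5-diallyl-2,4,6-trihydroxyphenyl)(phenyl)methanone | C=CCc1c(O)c(CC=C)c(O)c(C(=O)c2ccccc2)c1O
F4 | step 1 | (2,4,6-trihydroxyphenyl)(phenyl)methaniminium chloride | [NH2+]=C(c1ccccc1)c1c(O)cc(O)cc1O.[Cl-]
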